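**Plan**
- Retrosynthesis: the two disubstituted polyene double bonds C11=C12 and C11'=C12' (carotenoid numbering) are cut by Wittig disconnection. This gives a C15 ring phosphonium salt, the C10 trienedial and farnesyltriphenylphosphonium bromide. The C15 salt goes back to (R)-α-ionone.
- The only ring is then opened at C5–C6. In the cyclohexene ring the stereogenic CH (C6) is bound directly to the methyl-bearing alkene carbon C5 and is also allylic to the exocyclic C7=C8 double bond. C5–C6 is therefore a vinyl–allyl bond, and both of its ends can be drawn as electrophiles.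
- Key event: a nickel-catalysed, enantioconvergent, intramolecular reductive coupling of a (Z)-vinyl iodide with a racemic secondary allylic chloride. It should close the ring and fix the C4=C5 position, the E C7=C8 bond and the C6 configuration in one step.
- Forward order: acyclic chain (nitrile alkylation, α-iodo Wittig, alkenylzinc addition) → ring (step 7) → C15 salt; farnesyl salt + C10 dial → C25 aldehyde; C15 + C25 → C40.
- Stereochemistry: C6 (R) comes from the chiral bis(oxazoline) ligand on nickel, the racemic chloride centre being erased. The ring alkene geometry comes from the Z vinyl iodide. The chain double bonds come from (E,E)-farnesyl bromide, the E,E,E-dial and Wittig reaction followed by equilibration.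

Key step: step 7

Remark: 2-ethynyl-2-methyl-1,3-dioxolane (13) is taken as a purchased compound.
Remark: the sense of induction of the bis(oxazoline) ligand in step 7 cannot be predicted with confidence; the enantiomer used is whichever proves to favour 6R.

**Step 1**
Reactants: 1 isobutyronitrile; 2 2-(2-bromoethyl)-1,3-dioxolane
Product: 4 4-(1,3-dioxolan-2-yl)-2,2-dimethylbutanenitrile, via lithiated isobutyronitrile 3 (not isolated)
Conditions: LDA, THF, −78 °C; then 2, −78 °C → rt
Reagents that add atoms: none
Why: SN2 alkylation of the lithiated tertiary nitrile by a primary bromide should build the quaternary carbon that becomes the gem-dimethyl ring carbon C1.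

**Step 2**
Reactants: 4 4-(1,3-dioxolan-2-yl)-2,2-dimethylbutanenitrile
Product: 5 2,2-dimethyl-5-oxopentanenitrile
Conditions: 1 M aq. HCl, THF, rt
Reagents that add atoms: water, O
Why: Acid-catalysed acetal hydrolysis frees the unhindered aldehyde, while the tertiary nitrile is inert to dilute acid at room temperature.

**Step 3**
Reactants: 5 2,2-dimethyl-5-oxopentanenitrile; 6 ethyltriphenylphosphonium iodide
Product: 10 (5Z)-6-iodo-2,2-dimethylhept-5-enenitrile, via ethylidenetriphenylphosphorane 7 (not isolated), via (1-iodoethyl)triphenylphosphonium iodide 8 (not isolated), via (1-iodoethylidene)triphenylphosphorane 9 (not isolated)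
Conditions: 6, n-BuLi, THF, 0 °C; I2, −78 °C; NaHMDS, −20 °C; then 5, −78 °C → rt
Reagents that add atoms: iodine, II
Why: Wittig olefination with the α-iodo ylide (Stork–Zhao type) is kinetically selective for the Z vinyl iodide, with iodine cis to the chain, which is the geometry the ring double bond later requires.

**Step 4**
Reactants: 10 (5Z)-6-iodo-2,2-dimethylhept-5-enenitrile
Product: 12 (5Z)-6-iodo-2,2-dimethylhept-5-enal, via N-aluminated aldimine 11 (not isolated)
Conditions: DIBAL-H, CH2Cl2, −78 °C; then 1 M aq. HCl, 0 °C
Reagents that add atoms: water, O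
Why: DIBAL-H adds once to the hindered nitrile to give an aluminated imine that is stable at −78 °C and hydrolyses to the aldehyde on work-up; the vinyl iodide is inert.

**Step 5**
Reactants: 12 (5Z)-6-iodo-2,2-dimethylhept-5-enal; 13 2-ethynyl-2-methyl-1,3-dioxolane
Product: 16 rac-(1E,7Z)-8-iodo-4,4-dimethyl-1-(2-methyl-1,3-dioxolan-2-yl)nona-1,7-dien-3-ol, via alkenylzirconocene chloride 14 (not isolated), via alkenyl(methyl)zinc 15 (not isolated)
Conditions: 13, Cp2Zr(H)Cl, CH2Cl2, rt; Me2Zn, toluene, −65 °C; then 12, 0 °C; then H2O
Reagents that add atoms: none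
Why: Wipf alkenylation (syn hydrozirconation of the terminal alkyne, transmetalation to zinc, 1,2-addition to the non-enolisable aldehyde) should give the E allylic alcohol as a racemate; the carbinol centre is left uncontrolled on purpose because step 7 erases it.

**Step 6**
Reactants: 16 rac-(1E,7Z)-8-iodo-4,4-dimethyl-1-(2-methyl-1,3-dioxolan-2-yl)nona-1,7-dien-3-ol
Product: 17 rac-2-[(1E,7Z)-3-chloro-8-iodo-4,4-dimethylnona-1,7-dien-1-yl]-2-methyl-1,3-dioxolane
Conditions: PPh3, hexachloroacetone, CH2Cl2, 0 °C
Reagents that add atoms: hexachloroacetone, ClC(Cl)(Cl)C(=O)C(Cl)(Cl)Cl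
Why: Appel-type deoxychlorination under neutral conditions should spare the ketal and the vinyl iodide; any allylically transposed chloride formed alongside is carried on, since it gives the same allyl intermediate in step 7.

**Step 7**
Reactants: 17 rac-2-[(1E,7Z)-3-chloro-8-iodo-4,4-dimethylnona-1,7-dien-1-yl]-2-methyl-1,3-dioxolane
Product: 18 2-methyl-2-[(E)-2-[(1R)-2,6,6-trimethylcyclohex-2-en-1-yl]ethenyl]-1,3-dioxolane ((R)-α-ionone ethylene ketal)
Conditions: NiCl2(dme) (10 mol %), cis-fused 2,2'-(cyclopropane-1,1-diyl)bis(3a,8a-dihydro-8H-indeno[1,2-d]oxazole) (12 mol %, the enantiomer that delivers the (R)-ketal), Mn powder (3 equiv), DMA, 0 °C, 0.02 M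
Reagents that add atoms: none
Why: Proposed new method: zerovalent nickel inserts into the Z vinyl C–I bond with retention, a low-valent nickel species abstracts chlorine from the allylic C–Cl bond to give a planar C6–C7–C8 allyl radical (so both enantiomers of 17, and any transposed chloride, become one intermediate), the radical is captured at the ligand-bound vinylnickel centre, and C(sp2)–C(sp3) reductive elimination forms C5–C6 while manganese returns nickel to the zerovalent state. The closest known reaction types are the nickel/bis(oxazoline)-catalysed asymmetric reductive coupling of vinyl bromides with racemic benzylic chlorides and the nickel-catalysed enantioconvergent Negishi coupling of racemic secondary allylic chlorides; new here is the intramolecular use on an unsymmetrical 1,3-disubstituted allyl unit next to a quaternary carbon. The six-membered ring closes by reductive elimination from a seven-membered vinyl(allyl)nickelacycle bound at the proximal allyl terminus C6; bonding at the distal terminus C8 would need an eight-membered ring holding an E double bond and is excluded. The C6 stereocentre is set under catalyst control by the chiral bis(oxazoline) on nickel, because the substrate stereocentre is lost in the allyl radical and the diastereomeric allylnickel species can interconvert by reversible Ni–C homolysis before the bond-forming step. The step needs cross-selectivity between two electrophiles (secured by the tether and by the different activation modes of the C(sp2)–I and C(sp3)–Cl bonds), retention of the Z geometry at C4=C5 (only the Z vinylnickel can reach C6) and E geometry at C7=C8 (secured by the syn,syn arrangement of the two bulky allyl termini). High dilution should suppress intermolecular allyl dimerisation, and the gem-dimethyl group at C1 favours the folded conformer.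

**Step 8**
Reactants: 18 (R)-α-ionone ethylene ketal
Product: 19 (3E)-4-[(1R)-2,6,6-trimethylcyclohex-2-en-1-yl]but-3-en-2-one ((R)-α-ionone)
Conditions: 10% aq. oxalic acid, THF, rt
Reagents that add atoms: water, O
Why: Mild hydrolysis of the allylic ketal; dilute oxalic acid at room temperature should neither move the ring double bond into conjugation nor epimerise C6.

**Step 9**
Reactants: 19 (R)-α-ionone
Product: 20 (1E)-3-methyl-1-[(1R)-2,6,6-trimethylcyclohex-2-en-1-yl]penta-1,4-dien-3-ol (both C3 epimers)
Conditions: CH2=CHMgBr, THF, −30 → 0 °C; then H2O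
Reagents that add atoms: vinylmagnesium bromide, C=C[Mg]Br
Why: 1,2-Addition of a vinyl Grignard reagent to the enone carbonyl at low temperature (the usual course with ionones); the new carbinol centre forms as both epimers and is destroyed in step 10.

**Step 10**
Reactants: 20 (1E)-3-methyl-1-[(1R)-2,6,6-trimethylcyclohex-2-en-1-yl]penta-1,4-dien-3-ol
Product: 21 [(2E,4E)-3-methyl-5-[(1R)-2,6,6-trimethylcyclohex-2-en-1-yl]penta-2,4-dien-1-yl]triphenylphosphonium bromide
Conditions: PPh3·HBr, MeOH, rt, dark; crystallisation
Reagents that add atoms: triphenylphosphine hydrobromide, [Br-].[PH+](c1ccccc1)(c1ccccc1)c1ccccc1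
Why: Ionisation of the bis-allylic tertiary alcohol and capture of the pentadienyl cation by triphenylphosphine at the unhindered terminal carbon (SN1' allylic transposition, the standard entry to C15 carotenoid Wittig salts) should give mainly the 2E salt, purified by crystallisation; C6 is not part of the cation.

**Step 11**
Reactants: 22 (2E,6E)-farnesyl bromide
Product: 23 [(2E,6E)-3,7,11-trimethyldodeca-2,6,10-trien-1-yl]triphenylphosphonium bromide
Conditions: PPh3, toluene, rt, dark
Reagents that add atoms: triphenylphosphine, P(c1ccccc1)(c1ccccc1)c1ccccc1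
Why: SN2 quaternisation of triphenylphosphine by the primary allylic bromide at room temperature, without allylic transposition or double-bond isomerisation.

**Step 12**
Reactants: 23 farnesyltriphenylphosphonium bromide; 24 (2E,4E,6E)-2,7-dimethylocta-2,4,6-trienedial
Product: 26 (2E,4E,6E,8E,10E,14E)-2,7,11,15,19-pentamethylicosa-2,4,6,8,10,14,18-heptaenal, via farnesylidenetriphenylphosphorane 25 (not isolated)
Conditions: 24 (3 equiv), NaOMe, MeOH–CH2Cl2, 0 °C → rt, slow addition of 23; then I2 (cat.), hexane, daylight
Reagents that add atoms: none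
Why: Wittig reaction of the allylic ylide with the dialdehyde in excess, so that one formyl group reacts; the new disubstituted double bond forms as an E/Z mixture, and its hindered Z isomer is converted to E by iodine-catalysed equilibration.

**Step 13**
Reactants: 21 C15 phosphonium bromide; 26 C25 aldehyde
Product: 28 (6R)-7',8'-dihydro-ε,ψ-carotene (α-zeacarotene), via C15 ylide 27 (not isolated)
Conditions: NaOMe, MeOH–CH2Cl2, rt, Ar, dark; then heptane, reflux; crystallisation
Reagents that add atoms: none
Why: Wittig reaction joining the C15 ylide to the C25 aldehyde (the standard C15 + C25 carotenoid assembly); methoxide does not reach the doubly allylic C6–H, and Z isomers at the new double bond are equilibrated thermally to the all-E polyene.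

**Compound list**
1 | isobutyronitrile | CC(C)C#N | starting material
2 | 2-(2-bromoethyl)-1,3-dioxolane | BrCCC1OCCO1 | starting material
3 | lithiated isobutyronitrile (2-lithio-2-methylpropanenitrile) | [Li]C(C)(C)C#N | intermediate
4 | 4-(1,3-dioxolan-2-yl)-2,2-dimethylbutanenitrile | N#CC(C)(C)CCC1OCCO1 | intermediate
5 | 2,2-dimethyl-5-oxopentanenitrile | N#CC(C)(C)CCC=O | intermediate
6 | ethyltriphenylphosphonium iodide | CC[P+](c1ccccc1)(c1ccccc1)c1ccccc1.[I-] | starting material
7 | ethylidenetriphenylphosphorane | CC=P(c1ccccc1)(c1ccccc1)c1ccccc1 | intermediate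
8 | (1-iodoethyl)triphenylphosphonium iodide | CC(I)[P+](c1ccccc1)(c1ccccc1)c1ccccc1.[I-] | intermediate
9 | (1-iodoethylidene)triphenylphosphorane | CC(I)=P(c1ccccc1)(c1ccccc1)c1ccccc1 | intermediate
10 | (5Z)-6-iodo-2,2-dimethylhept-5-enenitrile | C/C(I)=C/CCC(C)(C)C#N | intermediate
11 | (5Z)-N-(diisobutylalumanyl)-6-iodo-2,2-dimethylhept-5-en-1-imine | C/C(I)=C/CCC(C)(C)C=N[Al](CC(C)C)CC(C)C | intermediate
12 | (5Z)-6-iodo-2,2-dimethylhept-5-enal | C/C(I)=C/CCC(C)(C)C=O | intermediate
13 | 2-ethynyl-2-methyl-1,3-dioxolane | C#CC1(C)OCCO1 | starting material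
14 | chloro[(E)-2-(2-methyl-1,3-dioxolan-2-yl)ethenyl]zirconocene | CC1(/C=C/[Zr](Cl)(C2C=CC=C2)C2C=CC=C2)OCCO1 | intermediate
15 | methyl[(E)-2-(2-methyl-1,3-dioxolan-2-yl)ethenyl]zinc | CC1(/C=C/[Zn]C)OCCO1 | intermediate
16 | rac-(1E,7Z)-8-iodo-4,4-dimethyl-1-(2-methyl-1,3-dioxolan-2-yl)nona-1,7-dien-3-ol | C/C(I)=C/CCC(C)(C)C(O)/C=C/C1(C)OCCO1 | intermediate
17 | rac-2-[(1E,7Z)-3-chloro-8-iodo-4,4-dimethylnona-1,7-dien-1-yl]-2-methyl-1,3-dioxolane | C/C(I)=C/CCC(C)(C)C(Cl)/C=C/C1(C)OCCO1 | intermediate
18 | 2-methyl-2-[(E)-2-[(1R)-2,6,6-trimethylcyclohex-2-en-1-yl]ethenyl]-1,3-dioxolane | CC1(/C=C/[C@H]2C(C)=CCCC2(C)C)OCCO1 | intermediate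
19 | (R)-α-ionone, (3E)-4-[(1R)-2,6,6-trimethylcyclohex-2-en-1-yl]but-3-en-2-one | CC(=O)/C=C/[C@H]1C(C)=CCCC1(C)C | intermediate
20 | (1E)-3-methyl-1-[(1R)-2,6,6-trimethylcyclohex-2-en-1-yl]penta-1,4-dien-3-ol (C3 epimers) | C=CC(C)(O)/C=C/[C@H]1C(C)=CCCC1(C)C | intermediate
21 | [(2E,4E)-3-methyl-5-[(1R)-2,6,6-trimethylcyclohex-2-en-1-yl]penta-2,4-dien-1-yl]triphenylphosphonium bromide | [Br-].c1ccccc1[P+](c1ccccc1)(c1ccccc1)C/C=C(C)/C=C/[C@H]1C(C)=CCCC1(C)C | intermediate
22 | (2E,6E)-farnesyl bromide, (2E,6E)-1-bromo-3,7,11-trimethyldodeca-2,6,10-triene | CC(C)=CCC/C(C)=C/CC/C(C)=C/CBr | starting material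
23 | [(2E,6E)-3,7,11-trimethyldodeca-2,6,10-trien-1-yl]triphenylphosphonium bromide | CC(C)=CCC/C(C)=C/CC/C(C)=C/C[P+](c1ccccc1)(c1ccccc1)c1ccccc1.[Br-] | intermediate
24 | (2E,4E,6E)-2,7-dimethylocta-2,4,6-trienedial | O=C/C(C)=C/C=C/C=C(C)/C=O | starting material
25 | farnesylidenetriphenylphosphorane | CC(C)=CCC/C(C)=C/CC/C(C)=C/C=P(c1ccccc1)(c1ccccc1)c1ccccc1 | intermediate
26 | (2E,4E,6E,8E,10E,14E)-2,7,11,15,19-pentamethylicosa-2,4,6,8,10,14,18-heptaenal | CC(C)=CCC/C(C)=C/CC/C(C)=C/C=C/C(C)=C/C=C/C=C(C)/C=O | intermediate
27 | [(2E,4E)-3-methyl-5-[(1R)-2,6,6-trimethylcyclohex-2-en-1-yl]penta-2,4-dien-1-ylidene]triphenylphosphorane | C(=P(c1ccccc1)(c1ccccc1)c1ccccc1)/C=C(C)/C=C/[C@H]1C(C)=CCCC1(C)C | intermediate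
28 | (6R)-7',8'-dihydro-ε,ψ-carotene (α-zeacarotene) | CC(C)=CCC/C(C)=C/CC/C(C)=C/C=C/C(C)=C/C=C/C=C(C)/C=C/C=C(C)/C=C/[C@H]1C(C)=CCCC1(C)C | target

**Step count and risks**
Total step count: 13. Longest linear sequence: 11 steps (steps 1–10, then step 13).

Steps most likely to fail:

1. **Step 7.** Enantiocontrol may be poor, either carbon–halogen bond may be reduced before the ring closes, allyl units may dimerise between molecules, or the allylnickel intermediate may lose a ketal oxygen by β-alkoxy elimination. The fallback uses known chemistry and is stereospecific instead of stereoconvergent. It sets out from 12 and 13 and returns at 18.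
   - Hydroboration of 13 with dicyclohexylborane, boron-to-zinc exchange with Me2Zn and addition to 12 under catalysis by (−)-3-exo-morpholinoisoborneol (catalytic asymmetric alkenylzinc addition) should give (1E,3S,7Z)-8-iodo-4,4-dimethyl-1-(2-methyl-1,3-dioxolan-2-yl)nona-1,7-dien-3-ol F1. The S sense is expected by analogy with simple aldehydes.
   - Pd(PPh3)4 and hexamethylditin should exchange iodine for tin with retention to give (1E,3S,7Z)-4,4-dimethyl-1-(2-methyl-1,3-dioxolan-2-yl)-8-(trimethylstannyl)nona-1,7-dien-3-ol F2.
   - Methyl chloroformate and pyridine give its allylic methyl carbonate F3.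
   - Pd2(dba)3, AsPh3 and LiCl in NMP then effect an intramolecular allyl–vinyl Stille coupling. Zerovalent palladium ionises the carbonate with inversion and delivers the vinyl group from the metal with retention, so the net inversion at C6 turns the 3S carbinol into the 6R ring of 18.

2. **Step 6.** The neopentylic allylic alcohol may ionise, with skeletal rearrangement or ketal opening, and the chloride may decompose on purification. The fallback avoids any C–O cleavage before the nickel step. It sets out from 16 and returns at 18. Methyl chloroformate and pyridine convert 16 into rac-methyl (1E,7Z)-8-iodo-4,4-dimethyl-1-(2-methyl-1,3-dioxolan-2-yl)nona-1,7-dien-3-yl carbonate F4. F4 is used in place of 17 under the step 7 conditions, where zerovalent nickel should ionise the carbonate to an allylnickel species that couples with the vinyl iodide.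

3. **Step 3.** Z control in the α-iodo Wittig reaction may be incomplete, and over-iodination may give a 1,1-diiodoalkene; the E iodide cannot cyclise in step 7. The fallback builds the geometry by a stereospecific coupling instead. It sets out from 5 and returns at 10.
   - Corey–Fuchs olefination (CBr4, PPh3) gives 6,6-dibromo-2,2-dimethylhex-5-enenitrile F5.
   - Palladium-catalysed trans-selective monomethylation (Me2Zn, PdCl2(DPEphos)) replaces the bromine trans to the chain and should give (5Z)-6-bromo-2,2-dimethylhept-5-enenitrile F6.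
   - Copper-catalysed halide exchange (CuI, NaI, trans-N,N'-dimethylcyclohexane-1,2-diamine, dioxane, 110 °C) with retention gives 10.

**Further compounds**
F1 | step 7 | (1E,3S,7Z)-8-iodo-4,4-dimethyl-1-(2-methyl-1,3-dioxolan-2-yl)nona-1,7-dien-3-ol | C/C(I)=C/CCC(C)(C)[C@@H](O)/C=C/C1(C)OCCO1
F2 | step 7 | (1E,3S,7Z)-4,4-dimethyl-1-(2-methyl-1,3-dioxolan-2-yl)-8-(trimethylstannyl)nona-1,7-dien-3-ol | C/C([Sn](C)(C)C)=C/CCC(C)(C)[C@@H](O)/C=C/C1(C)OCCO1
F3 | step 7 | methyl (1E,3S,7Z)-4,4-dimethyl-1-(2-methyl-1,3-dioxolan-2-yl)-8-(trimethylstannyl)nona-1,7-dien-3-yl carbonate | C/C([Sn](C)(C)C)=C/CCC(C)(C)[C@@H](OC(=O)OC)/C=C/C1(C)OCCO1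
F4 | step 6 | rac-methyl (1E,7Z)-8-iodo-4,4-dimethyl-1-(2-methyl-1,3-dioxolan-2-yl)nona-1,7-dien-3-yl carbonate | C/C(I)=C/CCC(C)(C)C(OC(=O)OC)/C=C/C1(C)OCCO1
F5 | step 3 | 6,6-dibromo-2,2-dimethylhex-5-enenitrile | N#CC(C)(C)CCC=C(Br)Br
F6 | step 3 | (5Z)-6-bromo-2,2-dimethylhept-5-enenitrile | C/C(Br)=C/CCC(C)(C)C#N
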